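At 20.0 min the south-west run held loose adduct, target and substrate summing to 99.0%, so I gave the dormant form no weight.

| flask | substrate | reagent | remark | time |
|---|---|---|---|---|
| south-west | 0.10 M (fed, over 12 min) | 0.14 M | run made earlier; the fed solution adds 0.10 times the starting volume |  |
| flask | 0.10 M (fed, over 12 min) | 0.0900 M | the fed solution adds 0.10 times the starting volume | 1.0 h |

south-west run (percent of the substrate charged)

| time / min | loose adduct / % | target / % | substrate / % |
|---|---|---|---|
| 1.00 | 10 | 0 | 3 |
| 3.00 | 18 | 9 | 0 |
| 5.00 | 26 | 17 | 2 |
| 8.00 | 29 | 31 | 3 |
| 10.0 | 32 | 45 | 5 |
| 15.0 | 23 | 70 | 6 |
| 20.0 | 16 | 78 | 5 |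

(standard deviation of a reading: 1.5 percentage points)

- target is meant together with its idle adduct
- every charge counts on the volume at the start, and the solution that is fed holds the whole dose
- the numbers in the tables scatter by 1.5 percentage points (one standard deviation)
- what may be going on: substrate + reagent <-> loose adduct; loose adduct <-> target; substrate <-> dormant form; reagent + target <-> idle adduct
- percentages count the whole charge, also what has not yet gone in

* time, not beyond 1.0 h, at which the flask holds most loose adduct
* the amount of loose adduct, in percent of the substrate charged, at that time

I followed one fed substrate molecule: it binds reagent, waits as loose adduct, then leaves as target. At the first fork, the south-west run at 10.0 min showed adduct above substrate, so I counted binding as prompt. Between 5.00 min and 10.0 min target rose 28 percentage points on a mean adduct of 29.0%, which read as a drain rate k of 0.193 min⁻¹. Feed rate over k gave a standing level of 43.2%. In this flask reagent is the limiting reagent, and fed substrate equals the reagent charged at 10.8 min.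

Which inputs mattered? Twice that k took 17 points off the estimate, so k had to be good. In the same reckoning, raising [reagent] to 0.14 M, where the feed ends before equivalence, added 1.1 points to the estimate. So I took the equivalence stock, 37.8%: the adduct that steady inflow, drained at k, has built by equivalence. I expected the peak near that moment and somewhat lower.

The forecast said 0.16 h and 30%: “The peak is broad”. Its height stood 7.8 points below my stock.

The flask peaked at 9.02 min, before equivalence, at 27.1%, below the stock.

    substrate + reagent ⇌ loose adduct, settled at all times (K = 150 M⁻¹)
    loose adduct ⇌ target (K = 5.10, k = 0.230 min⁻¹)
    substrate ⇌ dormant form (K = 3.50, k = 0.0350 min⁻¹)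
    reagent + target ⇌ idle adduct, settled at all times (K = 22.0 M⁻¹)

The largest single effect on that height was the slow addition of substrate: without it the flask reached 71.6% against 27.1%. In the neighbour flask with 0.022 M of reagent, equivalence came at 2.64 min, the stock was 17.2%, and its peak reached 10.4%.

The runs stem from a simulated flask with made-up constants, noise included.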